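**Retrosynthetic overview**

- Numbering: ring A = C1 (ether O), C2 (OH), C3 (H), C4 (Br), C5 (H), C6 (Br). Ring B = C1' (ether O), C2' (OH), C3' (H), C4', C5', C6' (Br).
- Feature: on ring A, C4-Br and C6-Br are para and ortho to the ether carbon C1 but meta to C2-O, so electrophilic bromination cannot reach them. Nitro groups at C4 and C6 can occupy these sites, activate C1 for ether formation, and later be converted into the bromines.
- Disconnections, backwards: both O-CH3 bonds (BBr3); C4-Br and C6-Br to the C4,C6-diamine (tetrazotisation, double Sandmeyer) and on to the C4,C6-dinitro ether (iron); C1-O by SNAr into the ring B phenol and a ring A chloride.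
- Ring B phenol: guaiacol takes three bromines at C4', C5', C6' under the direction of its own OH and OMe. Ring A chloride: 4-nitroguaiacol is nitrated at C6 and its OH is exchanged for Cl.
- No ring is built: both benzene rings are bought and are joined in step 4.

Key step: step 6

Assumption: the SMILES carries no stereodescriptor and the diaryl ether axis is taken as freely rotating, so the target is treated as achiral and no step has to set configuration.

**Route**

Step 1
Reactants: 1 guaiacol (2-methoxyphenol); 2 bromine
Product: 5 4,5,6-tribromoguaiacol (2,3,4-tribromo-6-methoxyphenol), via 4-bromoguaiacol 3 (not isolated), via 4,5-dibromoguaiacol 4 (not isolated)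
Conditions: Br2 (3.1 equiv), AcOH, 10 °C → rt → 45 °C; aq NaHSO3 wash, recrystallisation
Reagents that add atoms: bromine, BrBr
Why: Electrophilic aromatic bromination: OH sends the first bromine to C4' (para), OMe the second to C5' (para to OMe and less deactivated by the C4' bromine than the meta-related C6'), and OH the third to C6' (ortho), while C3', meta to OH and wedged between OMe and Br, should stay free as long as bromine is held at about three equivalents.

Step 2
Reactants: 6 4-nitroguaiacol (2-methoxy-4-nitrophenol); 7 nitric acid
Product: 8 4,6-dinitroguaiacol (2-methoxy-4,6-dinitrophenol)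
Conditions: 65% HNO3 (1.1 equiv), AcOH, 10 → 20 °C
Reagents that add atoms: nitric acid, O[N+](=O)[O-]
Why: Electrophilic aromatic nitration in which OH (ortho director) and the C4 nitro group (meta director) both point to C6, the same pattern as the nitration of vanillin ortho to its OH, and starting from the mononitro compound avoids the oxidative damage that free guaiacol suffers in nitric acid.

Step 3
Reactants: 8 4,6-dinitroguaiacol
Product: 10 2-chloro-1-methoxy-3,5-dinitrobenzene, via 2-methoxy-4,6-dinitrophenyl phosphorodichloridate 9 (not isolated)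
Conditions: POCl3 (excess), N,N-diethylaniline (1.1 equiv), 90 °C; poured on ice
Reagents that add atoms: phosphoryl chloride POCl3, O=P(Cl)(Cl)Cl
Why: Chlorodehydroxylation of an activated nitrophenol: O-phosphorylation turns the phenol oxygen into a dichlorophosphate leaving group and chloride displaces it by SNAr at C1, ortho and para to the nitro groups, as in the known conversions of picric acid and 2,4-dinitrophenols into their chlorides.

Step 4
Reactants: 5 4,5,6-tribromoguaiacol; 10 2-chloro-1-methoxy-3,5-dinitrobenzene
Product: 11 1,2,3-tribromo-5-methoxy-4-(2-methoxy-4,6-dinitrophenoxy)benzene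
Conditions: K2CO3 (1.5 equiv), dry DMF, 70 °C
Reagents that add atoms: none
Why: SNAr by addition-elimination through a Meisenheimer adduct: the C4 and C6 nitro groups make C1 electrophilic enough for the hindered, weakly basic phenoxide of 5, the ring A OMe is meta to both nitro groups and is not displaced, and the metal-free conditions leave the three C-Br bonds untouched.

Step 5
Reactants: 11 1,2,3-tribromo-5-methoxy-4-(2-methoxy-4,6-dinitrophenoxy)benzene
Product: 12 4-(2,3,4-tribromo-6-methoxyphenoxy)-5-methoxybenzene-1,3-diamine
Conditions: Fe powder (8 equiv), AcOH/EtOH/H2O, 70 °C; filtration through Celite, aq NaHCO3, under N2, used at once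
Reagents that add atoms: none
Why: Béchamp-type dissolving-metal reduction of nitroarenes, in which iron in weak acid takes both nitro groups to amines without the hydrodebromination that catalytic hydrogenation over palladium would risk.

Step 6
Reactants: 12 4-(2,3,4-tribromo-6-methoxyphenoxy)-5-methoxybenzene-1,3-diamine
Product: 14 1,2,3-tribromo-4-(2,4-dibromo-6-methoxyphenoxy)-5-methoxybenzene, via ring A bis(diazonium) bis(hydrogensulfate) 13 (not isolated)
Conditions: NaNO2 (2.2 equiv) in conc. H2SO4, 0-5 °C; 12 in AcOH added dropwise, 0-5 °C; urea (0.2 equiv); then poured into CuBr (2.5 equiv), 48% aq HBr, 0 → 70 °C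
Reagents that add atoms: CuBr, [Cu+].[Br-]; hydrobromic acid HBr, Br (bromine atoms of 14); NaNO2, [Na+].[O-]N=O; H2SO4, OS(=O)(=O)O (outer nitrogen atoms and counter-ions of 13 only)
Why: Nitrosonium hydrogensulfate converts both amino groups into diazonium groups (tetrazotisation) to give 13; on transfer into CuBr/HBr each diazonium group accepts one electron from monovalent copper and loses N2, and the aryl radical at C4 or C6 takes a bromine atom from the CuBr2 just formed, which returns CuBr, so that HBr is the net bromine source. The closest known reaction type is the double Sandmeyer halogenation of tetrazotised meta-phenylenediamines, including aryloxy-substituted diamines made from dinitro diaryl ethers. Two bonds are formed (C4-Br and C6-Br), no ring is closed and no stereocentre arises. The step needs chemoselectivity, because a diazonium ion must not attack C3 or C5 of diamine that has not yet reacted (azo coupling); feeding the diamine slowly into a surplus of nitrosating agent in concentrated acid prevents this, since every amino group still present is then an ammonium ion and the ring is deactivated. In the radical stage the substrate helps itself: both ring B positions ortho to the ether oxygen (C2' with OMe, C6' with Br) are substituted, so the C6 radical finds no C-H site for a Pschorr-type closure to a dibenzofuran and should be captured by the concentrated copper bromide instead.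

Step 7
Reactants: 14 1,2,3-tribromo-4-(2,4-dibromo-6-methoxyphenoxy)-5-methoxybenzene
Product: 16 3,4,5-tribromo-2-(2,4-dibromo-6-hydroxyphenoxy)phenol (target), via bis(dibromoboryloxy) diaryl ether 15 (not isolated)
Conditions: BBr3 (4 equiv), CH2Cl2, −78 °C → rt; then ice-water
Reagents that add atoms: boron tribromide BBr3, BrB(Br)Br (boron and bromine of 15 only; nothing but hydrogen stays in 16)
Why: Lewis-acid cleavage of aryl methyl ethers: BBr3 binds each OMe oxygen, bromide attacks the methyl carbon by SN2 and the aryloxyboranes are hydrolysed on work-up, while the diaryl ether C-O bonds (sp2 carbon on both sides) and the five C-Br bonds are inert.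

**Compound list**

| No. | Name | SMILES | Role |
|---|---|---|---|
| 1 | guaiacol (2-methoxyphenol) | COc1ccccc1O | starting material |
| 2 | bromine | BrBr | starting material |
| 3 | 4-bromoguaiacol (4-bromo-2-methoxyphenol) | COc1cc(Br)ccc1O | intermediate |
| 4 | 4,5-dibromoguaiacol (4,5-dibromo-2-methoxyphenol) | COc1cc(Br)c(Br)cc1O | intermediate |
| 5 | 4,5,6-tribromoguaiacol (2,3,4-tribromo-6-methoxyphenol) | COc1cc(Br)c(Br)c(Br)c1O | intermediate |
| 6 | 4-nitroguaiacol (2-methoxy-4-nitrophenol) | COc1cc(ccc1O)[N+](=O)[O-] | starting material |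
| 7 | nitric acid | O[N+](=O)[O-] | starting material |
| 8 | 4,6-dinitroguaiacol (2-methoxy-4,6-dinitrophenol) | COc1cc(cc(c1O)[N+](=O)[O-])[N+](=O)[O-] | intermediate |
| 9 | 2-methoxy-4,6-dinitrophenyl phosphorodichloridate | COc1cc(cc(c1OP(=O)(Cl)Cl)[N+](=O)[O-])[N+](=O)[O-] | intermediate |
| 10 | 2-chloro-1-methoxy-3,5-dinitrobenzene | COc1cc(cc(c1Cl)[N+](=O)[O-])[N+](=O)[O-] | intermediate |
| 11 | 1,2,3-tribromo-5-methoxy-4-(2-methoxy-4,6-dinitrophenoxy)benzene | COc1cc(cc(c1Oc1c(OC)cc(Br)c(Br)c1Br)[N+](=O)[O-])[N+](=O)[O-] | intermediate |
| 12 | 4-(2,3,4-tribromo-6-methoxyphenoxy)-5-methoxybenzene-1,3-diamine | COc1cc(N)cc(N)c1Oc1c(OC)cc(Br)c(Br)c1Br | intermediate |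
| 13 | 4-(2,3,4-tribromo-6-methoxyphenoxy)-5-methoxybenzene-1,3-bis(diazonium) bis(hydrogensulfate) | COc1cc([N+]#N)cc([N+]#N)c1Oc1c(OC)cc(Br)c(Br)c1Br.OS(=O)(=O)[O-].OS(=O)(=O)[O-] | intermediate |
| 14 | 1,2,3-tribromo-4-(2,4-dibromo-6-methoxyphenoxy)-5-methoxybenzene | COc1cc(Br)cc(Br)c1Oc1c(OC)cc(Br)c(Br)c1Br | intermediate |
| 15 | bis(dibromoboryloxy) diaryl ether (both phenol oxygens of the target carry BBr2) | BrB(Br)Oc1cc(Br)cc(Br)c1Oc1c(OB(Br)Br)cc(Br)c(Br)c1Br | intermediate |
| 16 | 3,4,5-tribromo-2-(2,4-dibromo-6-hydroxyphenoxy)phenol | Oc1cc(Br)cc(Br)c1Oc1c(O)cc(Br)c(Br)c1Br | target |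

Total step count: 7
Longest linear sequence: 6 (steps 2, 3, 4, 5, 6, 7, from 4-nitroguaiacol)

**Steps most likely to fail**

**1. Step 6 (key step).**
- What may go wrong: azo coupling between diazonium ions and diamine that is not yet diazotised. Water or bromide may also attack the doubly activated C1 of the tetrazonium ion and expel the ring B phenoxide. Reduction or hydrolysis may take the place of bromine transfer at one of the two sites.
- Fallback: the two bromines are introduced one after the other, so that neither a meta-diamine nor a tetrazonium ion ever exists. It sets out from 11 and comes back to the route at 14.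
- SnCl2·2H2O (3 equiv) in EtOH/HCl should reduce the crowded nitro group at C6 first, giving 2-(2,3,4-tribromo-6-methoxyphenoxy)-3-methoxy-5-nitroaniline F1.
- This weakly basic amine is diazotised with NaNO2 in conc. H2SO4/AcOH to 2-(2,3,4-tribromo-6-methoxyphenoxy)-3-methoxy-5-nitrobenzenediazonium hydrogensulfate F2.
- CuBr in 48% HBr converts this salt into 1,2,3-tribromo-4-(2-bromo-6-methoxy-4-nitrophenoxy)-5-methoxybenzene F3.
- Iron in AcOH/EtOH then reduces the remaining nitro group to give 3-bromo-5-methoxy-4-(2,3,4-tribromo-6-methoxyphenoxy)aniline F4.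
- A second diazotisation gives 3-bromo-5-methoxy-4-(2,3,4-tribromo-6-methoxyphenoxy)benzenediazonium hydrogensulfate F5, and a second Sandmeyer bromination with CuBr/HBr delivers 14.

**2. Step 4.**
- What may go wrong: addition of the hindered, weakly nucleophilic phenoxide to a carbon flanked by OMe and NO2 may be too slow. Hydrolysis of the chloride, or of the activated ether once formed, by traces of water would then take over.
- Fallback: the leaving group is changed so that the rate-limiting addition becomes much faster. It sets out from 10 and comes back at 11.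
- Halogen exchange (spray-dried KF, sulfolane, 120 °C), the reaction that turns 2,4-dinitrochlorobenzene into the fluoride, should give 2-fluoro-1-methoxy-3,5-dinitrobenzene F6.
- The fluoride is then joined to 5 with K2CO3 in dry DMSO near room temperature to give 11.

**3. Step 3.**
- What may go wrong: incomplete displacement of the dichlorophosphate, attack of the tertiary aniline on the activated chloride at 90 °C, and hydrolysis back to the phenol during the quench.
- Fallback: the chloride is bypassed and the phenol is activated as an N-arylpyridinium salt. It sets out from 8, with 5 as partner, and comes back at 11.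
- Compound 8 is treated with TsCl in dry pyridine. The first-formed 2-methoxy-4,6-dinitrophenyl 4-methylbenzenesulfonate F7 is attacked by pyridine at C1 to give 1-(2-methoxy-4,6-dinitrophenyl)pyridinium 4-methylbenzenesulfonate F8.
- Phenol 5 is then added and the mixture is heated in pyridine, so that the phenoxide displaces pyridine from C1 and gives 11.

**Further compounds**

F1 | step 6 | 2-(2,3,4-tribromo-6-methoxyphenoxy)-3-methoxy-5-nitroaniline | COc1cc(cc(N)c1Oc1c(OC)cc(Br)c(Br)c1Br)[N+](=O)[O-]
F2 | step 6 | 2-(2,3,4-tribromo-6-methoxyphenoxy)-3-methoxy-5-nitrobenzenediazonium hydrogensulfate | COc1cc(cc([N+]#N)c1Oc1c(OC)cc(Br)c(Br)c1Br)[N+](=O)[O-].OS(=O)(=O)[O-]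
F3 | step 6 | 1,2,3-tribromo-4-(2-bromo-6-methoxy-4-nitrophenoxy)-5-methoxybenzene | COc1cc(cc(Br)c1Oc1c(OC)cc(Br)c(Br)c1Br)[N+](=O)[O-]
F4 | step 6 | 3-bromo-5-methoxy-4-(2,3,4-tribromo-6-methoxyphenoxy)aniline | COc1cc(N)cc(Br)c1Oc1c(OC)cc(Br)c(Br)c1Br
F5 | step 6 | 3-bromo-5-methoxy-4-(2,3,4-tribromo-6-methoxyphenoxy)benzenediazonium hydrogensulfate | COc1cc([N+]#N)cc(Br)c1Oc1c(OC)cc(Br)c(Br)c1Br.OS(=O)(=O)[O-]
F6 | step 4 | 2-fluoro-1-methoxy-3,5-dinitrobenzene | COc1cc(cc(c1F)[N+](=O)[O-])[N+](=O)[O-]
F7 | step 3 | 2-methoxy-4,6-dinitrophenyl 4-methylbenzenesulfonate | COc1cc(cc(c1OS(=O)(=O)c1ccc(C)cc1)[N+](=O)[O-])[N+](=O)[O-]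
F8 | step 3 | 1-(2-methoxy-4,6-dinitrophenyl)pyridinium 4-methylbenzenesulfonate | COc1cc(cc(c1[n+]1ccccc1)[N+](=O)[O-])[N+](=O)[O-].Cc1ccc(cc1)S(=O)(=O)[O-]
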